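**Plan**

- Retrosynthesis: after removal of the three O-protecting groups, the first cut is the C2–C3 bond of the propan-1-one chain (carbinol carbon to the benzylic CH2 of the 4-methoxyphenyl ring), then the aryl–C(=O) bond, then the aryl–prenyl bond, ending at mirror-symmetric 4,6-dibromoresorcinol.
- Forward: no ring is formed; the chain is joined in the order aryl–prenyl, aryl–carbonyl, C2–C3, each fragment arriving in one step.
- Enabling feature: the carbinol carbon C2 lies between the ketone carbon C1 on the resorcinol ring and the benzylic C3, so it is the α-carbon of an α-alkoxy aryl ketone (a ketone glycolate) that enolises in one geometry. The acyl group (ring C1) and the prenyl group (ring C5) occupy the two equivalent positions flanking the hydroxyls at ring C2 and C4, so the two bromines of the starting resorcinol are interchangeable.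
- Stereochemistry: the only stereocentre (S at C2) is set during C2–C3 bond formation by a cinchonidine-derived quaternary ammonium phase-transfer catalyst and is carried through one mild acid deprotection.

Key step: step 5

Remark on the chemistry: the glycolate oxygen is carried as its bis(4-methoxyphenyl)methyl ether instead of an unsubstituted benzhydryl ether. The steric picture at the enolate is the same, but this ether ionises in dilute methanolic HCl, so neither hydrogenolysis nor strong acid is needed next to the prenyl group. It is assumed that the two remote methoxy groups do not change the face selectivity of the ion pair. 4-Methoxybenzyl bromide is taken as commercial and is filtered through basic alumina just before use.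

**Route**

Step 1
Reactants: 1 4,6-dibromobenzene-1,3-diol (4,6-dibromoresorcinol)
Product: 2 1,5-dibromo-2,4-bis(methoxymethoxy)benzene
Conditions: MOMCl (2.6 equiv), i-Pr2NEt (3 equiv), CH2Cl2, 0 °C → rt
Reagents that add atoms: chloromethyl methyl ether (MOMCl), COCCl
Why: O-alkylation of the two acidic bromophenol hydroxyls with an α-chloro ether (Williamson-type acetal formation) is routine and gives ethers that tolerate organolithium reagents and hydroxide base.

Step 2
Reactants: 2 1,5-dibromo-2,4-bis(methoxymethoxy)benzene; 3 1-bromo-3-methylbut-2-ene (prenyl bromide)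
Product: 5 1-bromo-2,4-bis(methoxymethoxy)-5-(3-methylbut-2-en-1-yl)benzene, via aryllithium 4 (not isolated)
Conditions: n-BuLi (1.0 equiv), THF, −78 °C; CuBr·SMe2 (10 mol %), then 3 (1.3 equiv), −78 → 0 °C
Reagents that add atoms: none
Why: bromine–lithium exchange on either of the two equivalent C–Br bonds gives a single monolithio species (a second exchange on the already anionic ring is slow), and copper-catalysed allylic substitution at the unhindered primary carbon of prenyl bromide should attach the linear prenyl group.

Step 3
Reactants: 6 2-chloro-N-methoxy-N-methylacetamide; 7 bis(4-methoxyphenyl)methanol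
Product: 9 2-[bis(4-methoxyphenyl)methoxy]-N-methoxy-N-methylacetamide, via sodium alkoxide 8 (not isolated)
Conditions: NaH (1.1 equiv), THF, 0 °C; then 6 (1.0 equiv), n-Bu4NI (5 mol %), 0 °C → rt
Reagents that add atoms: none
Why: Williamson ether synthesis, in which the secondary alkoxide displaces chloride from a carbonyl-activated primary carbon much faster than it attacks the hindered Weinreb carbonyl.

Step 4
Reactants: 5 1-bromo-2,4-bis(methoxymethoxy)-5-(3-methylbut-2-en-1-yl)benzene; 9 2-[bis(4-methoxyphenyl)methoxy]-N-methoxy-N-methylacetamide
Product: 12 2-[bis(4-methoxyphenyl)methoxy]-1-[2,4-bis(methoxymethoxy)-5-(3-methylbut-2-en-1-yl)phenyl]ethan-1-one, via aryllithium 10 (not isolated), via lithium hemiaminal 11 (not isolated)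
Conditions: n-BuLi (1.05 equiv), THF, −78 °C; 9 (1.1 equiv), −78 → −40 °C; AcOH (1.5 equiv), −78 °C, then aq. NaHCO3
Reagents that add atoms: none
Why: bromine–lithium exchange followed by the Weinreb ketone synthesis, in which the N,O-chelated tetrahedral adduct 11 survives until the quench so that the aryllithium adds only once and the ketone appears only after protonation.

Step 5
Reactants: 12 2-[bis(4-methoxyphenyl)methoxy]-1-[2,4-bis(methoxymethoxy)-5-(3-methylbut-2-en-1-yl)phenyl]ethan-1-one; 13 1-(bromomethyl)-4-methoxybenzene (4-methoxybenzyl bromide)
Product: 15 (2S)-2-[bis(4-methoxyphenyl)methoxy]-1-[2,4-bis(methoxymethoxy)-5-(3-methylbut-2-en-1-yl)phenyl]-3-(4-methoxyphenyl)propan-1-one, via cesium Z-enolate 14 (not isolated)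
Conditions: O(9)-allyl-N-(2,3,4-trifluorobenzyl)dihydrocinchonidinium bromide (10 mol %), CsOH·H2O (5 equiv), 13 (5 equiv), CH2Cl2–hexane 1:1, −35 °C
Reagents that add atoms: none
Why: Solid CsOH·H2O removes an α-proton of 12 at the solid–liquid interface to give enolate 14, held in the Z geometry with the enolate oxygen and the ether oxygen on the same side, which passes into the organic phase as a tight ion pair with the chiral ammonium cation and displaces bromide from 13 in an SN2 step that forms the C2–C3 bond. The closest known reaction type is the asymmetric phase-transfer (O'Donnell-type) alkylation, established for glycine imine esters and for O-diarylmethyl glycolates of 2-alkoxyaryl ketones with benzylic bromides, from which 12 differs only in remote substituents. No ring is closed. The new stereocentre C2 is controlled by the catalyst alone: the cinchonidinium cation is expected to cover the Re face of the enolate α-carbon, so that the electrophile enters from the Si face and gives S, the sense being confirmed on the first run by chiral HPLC and by the sign of rotation of 16. The step needs enantiofacial selectivity, secured by the single enolate geometry, the non-polar solvent pair and the low temperature that keep the ion pair tight and the uncatalysed interfacial reaction slow. It also needs mono- rather than dialkylation and C- rather than O-alkylation, secured by the hindered, less acidic tertiary α-C–H of 15 and by the soft benzylic electrophile, while the MOM ethers, the prenyl alkene and the diarylmethyl ether are inert to the base.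

Step 6
Reactants: 15 (2S)-2-[bis(4-methoxyphenyl)methoxy]-1-[2,4-bis(methoxymethoxy)-5-(3-methylbut-2-en-1-yl)phenyl]-3-(4-methoxyphenyl)propan-1-one
Product: 16 Lespeflorin C2, (2S)-1-[2,4-dihydroxy-5-(3-methylbut-2-en-1-yl)phenyl]-2-hydroxy-3-(4-methoxyphenyl)propan-1-one
Conditions: HCl (1 M in MeOH), MeOH–THF 4:1, 0 °C → rt (40 °C only if the para MOM ether lags); solid NaHCO3
Reagents that add atoms: none
Why: acid-catalysed acetal methanolysis of both MOM ethers and SN1 solvolysis of the doubly anisyl-stabilised diarylmethyl ether should proceed together, with methanol trapping both cations, under conditions too mild for chroman closure onto the prenyl group or for enolisation of the α-hydroxy ketone.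

**Compound list**

1 | 4,6-dibromobenzene-1,3-diol (4,6-dibromoresorcinol) | Oc1cc(O)c(Br)cc1Br | starting material
2 | 1,5-dibromo-2,4-bis(methoxymethoxy)benzene | COCOc1cc(OCOC)c(Br)cc1Br | intermediate
3 | 1-bromo-3-methylbut-2-ene (prenyl bromide) | CC(C)=CCBr | starting material
4 | [5-bromo-2,4-bis(methoxymethoxy)phenyl]lithium | [Li]c1cc(Br)c(OCOC)cc1OCOC | intermediate (not isolated)
5 | 1-bromo-2,4-bis(methoxymethoxy)-5-(3-methylbut-2-en-1-yl)benzene | COCOc1cc(OCOC)c(CC=C(C)C)cc1Br | intermediate
6 | 2-chloro-N-methoxy-N-methylacetamide | CON(C)C(=O)CCl | starting material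
7 | bis(4-methoxyphenyl)methanol | COc1ccc(C(O)c2ccc(OC)cc2)cc1 | starting material
8 | sodium bis(4-methoxyphenyl)methanolate | [Na+].[O-]C(c1ccc(OC)cc1)c1ccc(OC)cc1 | intermediate (not isolated)
9 | 2-[bis(4-methoxyphenyl)methoxy]-N-methoxy-N-methylacetamide | CON(C)C(=O)COC(c1ccc(OC)cc1)c1ccc(OC)cc1 | intermediate
10 | [2,4-bis(methoxymethoxy)-5-(3-methylbut-2-en-1-yl)phenyl]lithium | [Li]c1cc(CC=C(C)C)c(OCOC)cc1OCOC | intermediate (not isolated)
11 | lithium hemiaminal (tetrahedral adduct of 10 and 9, racemic at the new carbon) | [Li]OC(COC(c1ccc(OC)cc1)c1ccc(OC)cc1)(N(C)OC)c1cc(CC=C(C)C)c(OCOC)cc1OCOC | intermediate (not isolated)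
12 | 2-[bis(4-methoxyphenyl)methoxy]-1-[2,4-bis(methoxymethoxy)-5-(3-methylbut-2-en-1-yl)phenyl]ethan-1-one | O=C(COC(c1ccc(OC)cc1)c1ccc(OC)cc1)c1cc(CC=C(C)C)c(OCOC)cc1OCOC | intermediate
13 | 1-(bromomethyl)-4-methoxybenzene (4-methoxybenzyl bromide) | COc1ccc(CBr)cc1 | starting material
14 | cesium (Z)-enolate of 12 (drawn as the cesium salt; it reacts as the ion pair with the catalyst cation) | [Cs+].[O-]/C(=C\OC(c1ccc(OC)cc1)c1ccc(OC)cc1)c1cc(CC=C(C)C)c(OCOC)cc1OCOC | intermediate (not isolated)
15 | (2S)-2-[bis(4-methoxyphenyl)methoxy]-1-[2,4-bis(methoxymethoxy)-5-(3-methylbut-2-en-1-yl)phenyl]-3-(4-methoxyphenyl)propan-1-one | COc1ccc(C[C@H](OC(c2ccc(OC)cc2)c2ccc(OC)cc2)C(=O)c2cc(CC=C(C)C)c(OCOC)cc2OCOC)cc1 | intermediate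
16 | Lespeflorin C2, (2S)-1-[2,4-dihydroxy-5-(3-methylbut-2-en-1-yl)phenyl]-2-hydroxy-3-(4-methoxyphenyl)propan-1-one | COc1ccc(C[C@H](O)C(=O)c2cc(CC=C(C)C)c(O)cc2O)cc1 | target

**Count and risks**

Total step count: 6. Longest linear sequence: 5 steps (steps 1, 2, 4, 5, 6, from 1 to 16); step 3 supplies the side branch.

Steps most likely to fail:

1. Step 5. The ion pair may discriminate the enolate faces poorly, and the alkylation at the solid surface without the catalyst may erode the selectivity further. If only the sense is reversed, the pseudoenantiomeric cinchoninium salt would be tried first. If face control stays inadequate, the stereocentre would be taken from the chiral pool instead. O-Methyl-L-tyrosine (COc1ccc(C[C@H](N)C(=O)O)cc1) would be diazotised (NaNO2, aq. H2SO4, 0 °C → rt), which replaces NH2 by OH with net retention through the α-lactone, to give (S)-2-hydroxy-3-(4-methoxyphenyl)propanoic acid F1. Coupling with N,O-dimethylhydroxylamine hydrochloride (EDC·HCl, HOBt, i-Pr2NEt, CH2Cl2) would give (S)-2-hydroxy-N-methoxy-3-(4-methoxyphenyl)-N-methylpropanamide F2, and MOMCl with i-Pr2NEt would give its methoxymethyl ether (S)-N-methoxy-2-(methoxymethoxy)-3-(4-methoxyphenyl)-N-methylpropanamide F3. Aryllithium 10, generated from bromide 5 as in step 4, would be acylated by F3 to give (S)-1-[2,4-bis(methoxymethoxy)-5-(3-methylbut-2-en-1-yl)phenyl]-2-(methoxymethoxy)-3-(4-methoxyphenyl)propan-1-one F4, and methanolic HCl as in step 6 would remove the three MOM ethers. This branch sets out from 5 and rejoins the route at 16.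

2. Step 6. The diarylmethyl cation may be recaptured by the electron-rich resorcinol ring, the freed ortho phenol may close onto the prenyl group under acid, and prolonged acid contact may enolise the α-hydroxy ketone. The deprotection would then be split into two operations with an irreversible trap. Ether 15 would be treated with Et3SiH (3 equiv) and 1–2 % CF3CO2H in CH2Cl2 at −20 °C, where the cation is reduced to the diarylmethane while both phenols stay capped. This should give (S)-1-[2,4-bis(methoxymethoxy)-5-(3-methylbut-2-en-1-yl)phenyl]-2-hydroxy-3-(4-methoxyphenyl)propan-1-one F5. The MOM ethers of F5 would then be methanolysed over a sulfonic acid resin (H+ form) in MeOH at 40 °C, the resin being filtered off as soon as conversion is complete. This branch sets out from 15 and rejoins the route at 16.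

3. Step 2. The allylic substitution may occur with transposition to give the 1,1-dimethylallyl isomer, and lithium may migrate to the ring position between the two MOM ethers before the electrophile reacts. Aryllithium 4, made from 2 as before, would instead be quenched with allyl bromide, for which both modes of allylic attack give the same product, 1-bromo-2,4-bis(methoxymethoxy)-5-(prop-2-en-1-yl)benzene F6. Olefin cross-metathesis of F6 with excess 2-methylbut-2-ene (second-generation Grubbs catalyst, CH2Cl2, 40 °C) would then convert the allyl into the prenyl group. This branch sets out from 2 and rejoins the route at 5.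

**Further compounds**

F1 | step 5 | (S)-2-hydroxy-3-(4-methoxyphenyl)propanoic acid | COc1ccc(C[C@H](O)C(=O)O)cc1
F2 | step 5 | (S)-2-hydroxy-N-methoxy-3-(4-methoxyphenyl)-N-methylpropanamide | COc1ccc(C[C@H](O)C(=O)N(C)OC)cc1
F3 | step 5 | (S)-N-methoxy-2-(methoxymethoxy)-3-(4-methoxyphenyl)-N-methylpropanamide | COc1ccc(C[C@H](OCOC)C(=O)N(C)OC)cc1
F4 | step 5 | (S)-1-[2,4-bis(methoxymethoxy)-5-(3-methylbut-2-en-1-yl)phenyl]-2-(methoxymethoxy)-3-(4-methoxyphenyl)propan-1-one | COc1ccc(C[C@H](OCOC)C(=O)c2cc(CC=C(C)C)c(OCOC)cc2OCOC)cc1
F5 | step 6 | (S)-1-[2,4-bis(methoxymethoxy)-5-(3-methylbut-2-en-1-yl)phenyl]-2-hydroxy-3-(4-methoxyphenyl)propan-1-one | COc1ccc(C[C@H](O)C(=O)c2cc(CC=C(C)C)c(OCOC)cc2OCOC)cc1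
F6 | step 2 | 1-bromo-2,4-bis(methoxymethoxy)-5-(prop-2-en-1-yl)benzene | COCOc1cc(OCOC)c(CC=C)cc1Br
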